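**Retrosynthetic overview**
1. Target 9 ⇒ diol 8 + CO. The γ-lactone is closed last by hydroxyl-directed oxidative C–H carbonylation at one of the two equivalent ortho C–H bonds of the symmetric 3,5-dimethoxyphenyl ring (the symmetry-breaking key step).
2. Diol 8 ⇒ 3,5-dimethoxybenzaldehyde 5 + alkenol 4. The benzylic stereocentre is set by a one-pot hydroboration, boron–zinc exchange and catalytic enantioselective alkylzinc addition.
3. Alkenol 4 ⇒ undec-10-enyl Grignard + (S)-propylene oxide. The remote carbinol comes from the chiral pool.
4. Ring order: the benzene ring is bought; the lactone is the only ring formed, in the final step.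

Assumption: compounds 1, 2 and 5 and all reagents are purchased; one step is one flask with one isolation.

Step 1
Reactants: 1 11-bromoundec-1-ene; 2 (S)-2-methyloxirane
Product: 4 (S)-tetradec-13-en-2-ol, via undec-10-enylmagnesium bromide 3 (not isolated)
Conditions: Mg, THF, 40 °C; then CuBr·SMe2 (10 mol%), 2 (0.8 equiv), THF, −40 → 0 °C; 1 M HCl
Reagents that add atoms: none
Why: Copper-catalysed Grignard opening of a terminal epoxide (SN2 at the unsubstituted CH2); the carbinol centre is carried over unchanged from (S)-propylene oxide, so 4 is (S).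

Step 2
Reactants: 4 (S)-tetradec-13-en-2-ol; 5 3,5-dimethoxybenzaldehyde
Product: 8 (1S,14S)-1-(3,5-dimethoxyphenyl)pentadecane-1,14-diol, via bis-boryl adduct 6 (not isolated), via dialkylzinc 7 (not isolated)
Conditions: 4 (2.2 equiv), Et2BH (from BH3·SMe2 + 2 BEt3, 4.6 equiv), Et2O, 0 °C → rt; evaporate; Et2Zn (neat, 2.5 equiv), 0 °C, then 0.1 mmHg, 40 °C; toluene, Ti(OiPr)4 (2 equiv), (1R,2R)-1,2-bis(trifluoromethanesulfonamido)cyclohexane (8 mol%), 5 (1 equiv), −20 °C, 12 h; 1 M HCl
Reagents that add atoms: none
Why: Anti-Markovnikov hydroboration, Knochel boron–zinc exchange and Ti(OiPr)4/bis(triflamide)-catalysed enantioselective dialkylzinc addition to an aromatic aldehyde; the (1R,2R) ligand should deliver the alkyl group to the Si face of 5 and set C1 as (S) (the sense recalled for PhCHO + Et2Zn giving (S)-1-phenylpropan-1-ol, to be confirmed by Mosher analysis, with the (1S,2S) ligand in reserve), while the remote hydroxyl is masked in situ as its borinate or metal alkoxide and C14 is untouched.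

Step 3
Reactants: 8 (1S,14S)-1-(3,5-dimethoxyphenyl)pentadecane-1,14-diol
Product: 9 (3S)-3-[(13S)-13-hydroxytetradecyl]-5,7-dimethoxy-2-benzofuran-1(3H)-one
Conditions: Pd(OAc)2 (10 mol%), Ac-Gly-OH (20 mol%), AgOAc (2.5 equiv), Li2CO3 (1 equiv), CO (1 atm), DCE, 90 °C, 18 h
Reagents that add atoms: carbon monoxide, [C-]#[O+]
Why: Proposed new method: hydroxyl-directed oxidative C–H carbonylative lactonisation of a secondary benzylic alcohol, in which the benzylic OH and CO give an alkoxycarbonyl–palladium species on divalent palladium, carboxylate-assisted palladation at either of the two equivalent ortho C–H bonds (each para to one OMe and ortho to the other, so strongly activated) gives a six-membered acyl palladacycle, C–C reductive elimination closes the lactone and AgOAc returns zerovalent palladium to the divalent state; the closest known reaction types are the hydroxyl-directed C–H carbonylation of phenethyl alcohols to isochromanones and the amine-directed carbonylation of benzylamines to isoindolinones with Pd(OAc)2/CO/oxidant; the reaction stops after one carbonylation because the directing OH is consumed, the remote OH cannot reach the ring, and no C–O bond at a stereocentre is broken, so C3 stays (S).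

**Compound list**
1 | 11-bromoundec-1-ene | C=CCCCCCCCCCBr | starting material
2 | (S)-2-methyloxirane ((S)-propylene oxide) | C[C@H]1CO1 | starting material
3 | undec-10-enylmagnesium bromide | C=CCCCCCCCCC[Mg]Br | intermediate
4 | (S)-tetradec-13-en-2-ol | C=CCCCCCCCCCC[C@H](C)O | intermediate
5 | 3,5-dimethoxybenzaldehyde | COc1cc(OC)cc(C=O)c1 | starting material
6 | diethyl{(13S)-13-[(diethylboranyl)oxy]tetradecyl}borane (bis-boryl adduct) | CCB(CC)CCCCCCCCCCCCC[C@H](C)OB(CC)CC | intermediate
7 | bis{(13S)-13-[(diethylboranyl)oxy]tetradecyl}zinc (dialkylzinc, idealised; an ethylzinc alkoxide form is equally competent) | CCB(CC)O[C@@H](C)CCCCCCCCCCCC[Zn]CCCCCCCCCCCC[C@H](C)OB(CC)CC | intermediate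
8 | (1S,14S)-1-(3,5-dimethoxyphenyl)pentadecane-1,14-diol | COc1cc(OC)cc(c1)[C@H](CCCCCCCCCCCC[C@H](C)O)O | intermediate
9 | (3S)-3-[(13S)-13-hydroxytetradecyl]-5,7-dimethoxy-2-benzofuran-1(3H)-one | COc1cc(OC)c2c(c1)[C@H](CCCCCCCCCCCC[C@H](C)O)OC2=O | target

**Totals and risks**
Total step count: 3. Longest linear sequence: 3 (1 → 4 → 8 → 9; 2 and 5 are bought).

The steps most likely to fail are, in order, step 3, step 2 and step 1.

Step 3 is the greatest risk. Divalent palladium may oxidise the benzylic alcohol to the aryl ketone (the CO atmosphere should slow β-hydride elimination, but this is untested), the electron-rich arene may homocouple, and palladation next to an OMe group is hindered. The fallback sets out from 8 and changes from C–H activation to electrophilic halogenation followed by cross-coupling carbonylation. N-iodosuccinimide in MeCN at 0 °C iodinates the ring ortho to the carbinol and para to OMe, giving (1S,14S)-1-(2-iodo-3,5-dimethoxyphenyl)pentadecane-1,14-diol F5. Zerovalent-palladium-catalysed carbonylative lactonisation (Pd(OAc)2/dppf, K2CO3, CO 1 atm, DMF, 80 °C) then comes back to the route at 9. Neither operation oxidises the alcohols.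

Step 2 is the second risk. The free hydroxyl may aggregate the zinc reagent and lower rate or ee, one of the two alkyl groups on zinc is lost, and a minor (1R,14S) diastereomer would be hard to remove. The fallback sets out from 4 and sets the benzylic centre by ketone reduction instead of alkyl addition. Hydroboration of 4 with 9-BBN (2.2 equiv, THF) gives 9-[(13S)-13-(9-borabicyclo[3.3.1]nonan-9-yloxy)tetradecyl]-9-borabicyclo[3.3.1]nonane F3. This is used in the same flask in a carbonylative Suzuki–Miyaura coupling with 1-iodo-3,5-dimethoxybenzene (PdCl2(dppf), K3PO4, CO 1 atm, THF, 50 °C) to give (S)-14-hydroxy-1-(3,5-dimethoxyphenyl)pentadecan-1-one F4. Noyori transfer hydrogenation with RuCl[(S,S)-TsDPEN](p-cymene) in HCO2H/Et3N, which gives (S)-1-arylalkanols, comes back to the route at 8.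

Step 1 is the least risky; the likely faults are bromohydrin formation and incomplete regiocontrol. The fallback sets out from 1 and replaces the chiral-pool epoxide opening by enolate alkylation and biocatalytic reduction. Alkylation of lithiated acetone N,N-dimethylhydrazone (LiN(iPr)2, THF, −78 → 0 °C) with 1 gives tetradec-13-en-2-one N,N-dimethylhydrazone F1. Hydrolysis with aqueous oxalic acid/Et2O gives tetradec-13-en-2-one F2. Reduction with a Prelog-selective alcohol dehydrogenase (Rhodococcus ruber ADH, NADH, 2-propanol, pH 7 buffer) gives the (S)-alcohol and comes back to the route at 4.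

**Further compounds**
F1 | step 1 | tetradec-13-en-2-one N,N-dimethylhydrazone | C=CCCCCCCCCCCC(C)=NN(C)C
F2 | step 1 | tetradec-13-en-2-one | C=CCCCCCCCCCCC(C)=O
F3 | step 2 | 9-[(13S)-13-(9-borabicyclo[3.3.1]nonan-9-yloxy)tetradecyl]-9-borabicyclo[3.3.1]nonane | C[C@H](OB1C2CCCC1CCC2)CCCCCCCCCCCCB1C2CCCC1CCC2
F4 | step 2 | (S)-14-hydroxy-1-(3,5-dimethoxyphenyl)pentadecan-1-one | COc1cc(OC)cc(c1)C(=O)CCCCCCCCCCCC[C@H](C)O
F5 | step 3 | (1S,14S)-1-(2-iodo-3,5-dimethoxyphenyl)pentadecane-1,14-diol | COc1cc(OC)c(I)c(c1)[C@H](CCCCCCCCCCCC[C@H](C)O)O
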